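The route rests on disconnecting the two remote phenolic C–O bonds, C6–O on benzo ring A of the isocoumarin and C4'–O on the pendant ring B. In the deoxy diaryl ether these are the only aromatic C–H bonds whose two ring neighbours (C5/C7 and C3'/C5') both carry hydrogen, so one iridium-catalysed, sterically governed double C–H borylation followed by oxidation in the same flask installs both hydroxyls. The precursor, 8-(2-methoxy-6-pentylphenoxy)-3-pentylisocoumarin 10, is assembled from o-vanillin, 2-bromo-6-fluorobenzaldehyde and 1-heptyne by Wittig/hydrogenation, fluoride displacement, Sonogashira coupling, Pinnick oxidation and acid-catalysed 6-endo lactonisation; a final BBr3 demethylation gives the target.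

Key step: step 7

Remark: the target has no stereocentre. Alkene 3 is carried as an E/Z mixture (Z expected to predominate, and the SMILES shows Z) because step 2 removes the geometry.

Step 1
Reactants: 1 o-vanillin (2-hydroxy-3-methoxybenzaldehyde); 2 butyltriphenylphosphonium bromide
Product: 3 2-methoxy-6-[(Z)-pent-1-en-1-yl]phenol (E/Z mixture)
Conditions: 2 (2.2 equiv), KOtBu (2.2 equiv), THF, 0 °C to rt; aq NH4Cl
Reagents that add atoms: none
Why: Wittig olefination, in which excess non-stabilised ylide first converts the phenol into its phenoxide and then olefinates the aldehyde, the alkene geometry being irrelevant because the double bond is hydrogenated next.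

Step 2
Reactants: 3 2-methoxy-6-[(Z)-pent-1-en-1-yl]phenol
Product: 4 2-methoxy-6-pentylphenol
Conditions: H2 (1 atm), 10% Pd/C, EtOAc, rt
Reagents that add atoms: none
Why: Heterogeneous catalytic hydrogenation should saturate the styrenyl double bond while the arene, the phenol and the methyl ether stay inert at room temperature and one atmosphere.

Step 3
Reactants: 4 2-methoxy-6-pentylphenol; 5 2-bromo-6-fluorobenzaldehyde
Product: 6 2-bromo-6-(2-methoxy-6-pentylphenoxy)benzaldehyde
Conditions: K2CO3 (1.5 equiv), DMF, 90 °C
Reagents that add atoms: none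
Why: Nucleophilic aromatic substitution (addition–elimination), in which the phenoxide of 4 attacks the fluorine-bearing carbon ortho to the formyl group, the aldehyde stabilises the Meisenheimer adduct, and fluoride leaves far faster than bromide, so the bromide is kept for step 4.

Step 4
Reactants: 6 2-bromo-6-(2-methoxy-6-pentylphenoxy)benzaldehyde; 7 1-heptyne
Product: 8 2-(hept-1-yn-1-yl)-6-(2-methoxy-6-pentylphenoxy)benzaldehyde
Conditions: PdCl2(PPh3)2 (3 mol%), CuI (5 mol%), Et3N, THF (degassed), 50 °C
Reagents that add atoms: none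
Why: Sonogashira coupling, in which the aryl bromide ortho to the electron-withdrawing formyl group adds readily to zerovalent palladium and couples with the copper acetylide of 7 while the aldehyde and both ethers are spectators.

Step 5
Reactants: 8 2-(hept-1-yn-1-yl)-6-(2-methoxy-6-pentylphenoxy)benzaldehyde
Product: 9 2-(hept-1-yn-1-yl)-6-(2-methoxy-6-pentylphenoxy)benzoic acid
Conditions: NaClO2, NaH2PO4, 2-methyl-2-butene (excess), t-BuOH/H2O, rt
Reagents that add atoms: sodium chlorite, [Na+].[O-]Cl=O
Why: Pinnick oxidation, in which chlorous acid oxidises the hindered aldehyde to the acid without touching the alkyne and 2-methyl-2-butene traps the hypochlorous acid that could otherwise chlorinate the electron-rich ring B.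

Step 6
Reactants: 9 2-(hept-1-yn-1-yl)-6-(2-methoxy-6-pentylphenoxy)benzoic acid
Product: 10 8-(2-methoxy-6-pentylphenoxy)-3-pentylisocoumarin (8-(2-methoxy-6-pentylphenoxy)-3-pentyl-1H-isochromen-1-one)
Conditions: TfOH (10 mol%), ClCH2CH2Cl, rt to 50 °C
Reagents that add atoms: none
Why: Brønsted acid-catalysed 6-endo-dig cycloisomerisation of a 2-alkynylbenzoic acid, in which attack of the carbonyl oxygen on the distal carbon of the protonated alkyne passes through an aromatic 1-hydroxy-2-benzopyrylium ion and so favours the isocoumarin over the 5-exo alkylidene phthalide that silver salts or bases tend to give with alkyl-substituted alkynes.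

Step 7
Reactants: 10 8-(2-methoxy-6-pentylphenoxy)-3-pentylisocoumarin; 11 bis(pinacolato)diboron
Product: 13 6-hydroxy-8-(4-hydroxy-2-methoxy-6-pentylphenoxy)-3-pentylisocoumarin, via bis(pinacol boronate) 12 (not isolated)
Conditions: [Ir(OMe)(cod)]2 (3 mol%), 4,4'-di-tert-butyl-2,2'-bipyridine (6 mol%), 11 (3 equiv), THF, 80 °C; then NaBO3·4H2O, THF/H2O, rt; aq NH4Cl
Reagents that add atoms: sodium perborate (NaBO3·4H2O), [Na+].[Na+].O[B-]1(O)OO[B-](O)(O)OO1
Why: The bipyridine-ligated tris(boryl) complex of trivalent iridium formed from [Ir(OMe)(cod)]2 and 11 cleaves an aryl C–H bond and C–B reductive elimination releases the aryl boronate, after which perborate adds to each boron and a 1,2-shift of the aryl group from boron to oxygen, followed by hydrolysis, leaves the phenol at exactly the borylated carbon. The closest known reaction type is the sterically controlled iridium-catalysed C–H borylation of 1,3- and 1,2,3-substituted arenes with one-pot oxidation to phenols. No ring is closed and no stereocentre is created. The step needs C6 on ring A and C4' on ring B only, and the substrate secures this because these are the sole C–H bonds whose two neighbours carry hydrogen: C5–H lies next to the ring fusion and peri to C4–H, C7–H is ortho to the C8 aryloxy group, C3'–H is ortho to the methoxy group, C5'–H is ortho to the pentyl chain, and the vinylic C4–H is wedged between the C3 pentyl group and C4a. The electron-poor ring A should borylate first, so excess 11 and heating are used to carry the electron-rich ring B to completion, after which no unhindered C–H bond remains. The mildly basic perborate should leave the enol lactone, the diaryl ether and the methyl ether untouched, and the acidic work-up recloses any lactone that has opened.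

Step 8
Reactants: 13 6-hydroxy-8-(4-hydroxy-2-methoxy-6-pentylphenoxy)-3-pentylisocoumarin
Product: 14 8-(2,4-dihydroxy-6-pentylphenoxy)-6-hydroxy-3-pentylisocoumarin (target)
Conditions: BBr3 (5 equiv), CH2Cl2, −78 °C to rt; then H2O
Reagents that add atoms: none
Why: Lewis acid ether cleavage with BBr3, in which boron binds the anisole oxygen and bromide removes the methyl group by SN2 attack, whereas the diaryl ether has no sp3 C–O bond, isocoumarin lactones tolerate such demethylations, and the excess reagent covers the two free phenols, whose aryl borates hydrolyse on work-up.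

Compound list
1 | o-vanillin (2-hydroxy-3-methoxybenzaldehyde) | COc1cccc(C=O)c1O | starting material
2 | butyltriphenylphosphonium bromide | CCCC[P+](c1ccccc1)(c1ccccc1)c1ccccc1.[Br-] | starting material
3 | 2-methoxy-6-[(Z)-pent-1-en-1-yl]phenol (E/Z mixture, Z drawn) | CCC/C=C\c1cccc(OC)c1O | intermediate
4 | 2-methoxy-6-pentylphenol | CCCCCc1cccc(OC)c1O | intermediate
5 | 2-bromo-6-fluorobenzaldehyde | O=Cc1c(F)cccc1Br | starting material
6 | 2-bromo-6-(2-methoxy-6-pentylphenoxy)benzaldehyde | O=Cc1c(Br)cccc1Oc1c(OC)cccc1CCCCC | intermediate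
7 | 1-heptyne | CCCCCC#C | starting material
8 | 2-(hept-1-yn-1-yl)-6-(2-methoxy-6-pentylphenoxy)benzaldehyde | CCCCCC#Cc1cccc(Oc2c(OC)cccc2CCCCC)c1C=O | intermediate
9 | 2-(hept-1-yn-1-yl)-6-(2-methoxy-6-pentylphenoxy)benzoic acid | CCCCCC#Cc1cccc(Oc2c(OC)cccc2CCCCC)c1C(=O)O | intermediate
10 | 8-(2-methoxy-6-pentylphenoxy)-3-pentylisocoumarin | CCCCCc1cc2cccc(Oc3c(OC)cccc3CCCCC)c2c(=O)o1 | intermediate
11 | bis(pinacolato)diboron | CC1(C)OB(OC1(C)C)B1OC(C)(C)C(C)(C)O1 | starting material
12 | 8-[2-methoxy-6-pentyl-4-(4,4,5,5-tetramethyl-1,3,2-dioxaborolan-2-yl)phenoxy]-3-pentyl-6-(4,4,5,5-tetramethyl-1,3,2-dioxaborolan-2-yl)isocoumarin (not isolated) | CCCCCc1cc2cc(B3OC(C)(C)C(C)(C)O3)cc(Oc3c(OC)cc(B4OC(C)(C)C(C)(C)O4)cc3CCCCC)c2c(=O)o1 | intermediate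
13 | 6-hydroxy-8-(4-hydroxy-2-methoxy-6-pentylphenoxy)-3-pentylisocoumarin | CCCCCc1cc2cc(O)cc(Oc3c(OC)cc(O)cc3CCCCC)c2c(=O)o1 | intermediate
14 | 8-(2,4-dihydroxy-6-pentylphenoxy)-6-hydroxy-3-pentylisocoumarin | CCCCCc1cc2cc(O)cc(Oc3c(O)cc(O)cc3CCCCC)c2c(=O)o1 | target

Total step count: 8. Longest linear sequence: 8 steps (1 to 14).

Steps most likely to fail

Step 7. The second borylation, on the electron-rich and trisubstituted ring B, may stall at the mono-boronate. Under forcing conditions it may also lose site control next to the small methoxy group, so that a mixture of hydroxylation patterns results. The fallback sets out from 4 and comes back at 14; it brings the ring B oxygen in by classical chemistry and leaves only the easy ring A for C–H borylation.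
- Bromination of 4 para to the free hydroxyl (NBS, MeCN, 0 °C) should give 4-bromo-2-methoxy-6-pentylphenol F1.
- Copper-catalysed methoxylation (NaOMe, CuI, DMF/MeOH, 110 °C) should give 2,4-dimethoxy-6-pentylphenol F2.
- Under the conditions of steps 3 to 6, F2 and 5 should give 2-bromo-6-(2,4-dimethoxy-6-pentylphenoxy)benzaldehyde F3. Coupling with 7 then gives 2-(2,4-dimethoxy-6-pentylphenoxy)-6-(hept-1-yn-1-yl)benzaldehyde F4, oxidation gives 2-(2,4-dimethoxy-6-pentylphenoxy)-6-(hept-1-yn-1-yl)benzoic acid F5, and TfOH closure gives 8-(2,4-dimethoxy-6-pentylphenoxy)-3-pentylisocoumarin F6.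
- In F6 both ring B hydrogens are flanked (C3' between two methoxy groups, C5' between methoxy and pentyl). The same iridium catalyst with 11 (1.2 equiv) at rt to 50 °C should therefore borylate C6 alone, giving 8-(2,4-dimethoxy-6-pentylphenoxy)-3-pentyl-6-(4,4,5,5-tetramethyl-1,3,2-dioxaborolan-2-yl)isocoumarin F7.
- NaBO3 oxidation converts F7 into 8-(2,4-dimethoxy-6-pentylphenoxy)-6-hydroxy-3-pentylisocoumarin F8, and BBr3 cleaves both methyl ethers to deliver 14.

Step 6. Closure through the proximal alkyne carbon (5-exo) may compete with the 6-endo closure and divert material to the alkylidene phthalide. The fallback sets out from 9 and comes back at 10; it replaces proton-catalysed cycloisomerisation by an electrophile-driven closure of the ester with a removable C4 substituent.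
- Esterification (MeI, K2CO3, DMF, rt) should give methyl 2-(hept-1-yn-1-yl)-6-(2-methoxy-6-pentylphenoxy)benzoate F9.
- Iodocyclisation (I2, CH2Cl2, rt), in which the ester carbonyl oxygen opens the iodonium ion at the distal carbon with loss of methyl iodide, should give 4-iodo-8-(2-methoxy-6-pentylphenoxy)-3-pentylisocoumarin F10. Iodine is preferred to ICl to spare ring B.
- Hydrodeiodination (Pd(PPh3)4, HCO2H/Et3N, DMF, 60 °C) returns 10.

Step 3. Attack by the doubly ortho-substituted phenoxide may be slow enough that base-induced degradation of the aldehyde electrophile outruns the substitution. The fallback sets out from 4 and comes back at 6; it uses a stronger, base-stable activating group and adjusts the oxidation level afterwards.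
- Substitution of 4 on commercial 2-bromo-6-fluorobenzonitrile (N#Cc1c(F)cccc1Br; K2CO3, DMF, 90 °C) should give 2-bromo-6-(2-methoxy-6-pentylphenoxy)benzonitrile F11.
- Partial reduction (i-Bu2AlH, toluene, −78 to 0 °C; aq HCl) and hydrolysis of the aldimine gives 6.

Further compounds
F1 | step 7 | 4-bromo-2-methoxy-6-pentylphenol | CCCCCc1cc(Br)cc(OC)c1O
F2 | step 7 | 2,4-dimethoxy-6-pentylphenol | CCCCCc1cc(OC)cc(OC)c1O
F3 | step 7 | 2-bromo-6-(2,4-dimethoxy-6-pentylphenoxy)benzaldehyde | O=Cc1c(Br)cccc1Oc1c(OC)cc(OC)cc1CCCCC
F4 | step 7 | 2-(2,4-dimethoxy-6-pentylphenoxy)-6-(hept-1-yn-1-yl)benzaldehyde | CCCCCC#Cc1cccc(Oc2c(OC)cc(OC)cc2CCCCC)c1C=O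
F5 | step 7 | 2-(2,4-dimethoxy-6-pentylphenoxy)-6-(hept-1-yn-1-yl)benzoic acid | CCCCCC#Cc1cccc(Oc2c(OC)cc(OC)cc2CCCCC)c1C(=O)O
F6 | step 7 | 8-(2,4-dimethoxy-6-pentylphenoxy)-3-pentylisocoumarin | CCCCCc1cc2cccc(Oc3c(OC)cc(OC)cc3CCCCC)c2c(=O)o1
F7 | step 7 | 8-(2,4-dimethoxy-6-pentylphenoxy)-3-pentyl-6-(4,4,5,5-tetramethyl-1,3,2-dioxaborolan-2-yl)isocoumarin | CCCCCc1cc2cc(B3OC(C)(C)C(C)(C)O3)cc(Oc3c(OC)cc(OC)cc3CCCCC)c2c(=O)o1
F8 | step 7 | 8-(2,4-dimethoxy-6-pentylphenoxy)-6-hydroxy-3-pentylisocoumarin | CCCCCc1cc2cc(O)cc(Oc3c(OC)cc(OC)cc3CCCCC)c2c(=O)o1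
F9 | step 6 | methyl 2-(hept-1-yn-1-yl)-6-(2-methoxy-6-pentylphenoxy)benzoate | CCCCCC#Cc1cccc(Oc2c(OC)cccc2CCCCC)c1C(=O)OC
F10 | step 6 | 4-iodo-8-(2-methoxy-6-pentylphenoxy)-3-pentylisocoumarin | CCCCCc1oc(=O)c2c(Oc3c(OC)cccc3CCCCC)cccc2c1I
F11 | step 3 | 2-bromo-6-(2-methoxy-6-pentylphenoxy)benzonitrile | N#Cc1c(Br)cccc1Oc1c(OC)cccc1CCCCC
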